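**Retrosynthetic overview**
- The last C–C bond made is the aryl–CH2 bond of the keto-alcohol arm. A nickel-catalysed radical cross-electrophile coupling joins the fully assembled aryl bromide polyester to an unprotected (R)-chloro-hydroxy ketone; hydrogenolysis then frees the target.
- The central ester is cut into an acid and an alcohol that both come from one bromo ester. The alcohol is made by a second radical coupling of that bromo ester with (R)-methyloxirane.
- The bromo ester comes from Mitsunobu inversion of an (S)-3-hydroxybutanoate with 2,4-bis(benzyloxy)-6-bromobenzoic acid.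
- No ring is built: both benzene rings come from 3-bromophenol (borylation/oxidation, benzylation, formylation, oxidation). All four stereocentres come from C3/C4 chiral-pool pieces.

Assumption: all four stereocentres of the given SMILES are read as R; 3-bromophenol, (S)-3-hydroxybutanoic acid, (R)-methyloxirane and methyl (R)-3-hydroxybutanoate are taken as commercial.

**Step 1**
Reactants: 1 3-bromophenol
Product: 3 5-bromobenzene-1,3-diol, via bis-boryl arene 2 (not isolated)
Conditions: HBpin (3 equiv), [Ir(OMe)(cod)]2 (1.5 mol %), 4,4'-di-tert-butyl-2,2'-bipyridine (3 mol %), THF, 80 °C; then KHSO5 (as 2KHSO5·KHSO4·K2SO4), acetone/H2O, rt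
Reagents that add atoms: potassium peroxymonosulfate, [K+].[O-]S(=O)(=O)OO
Why: Iridium-catalysed C–H borylation is sterically controlled, so after in-flask O-borylation only C5, the one C–H with no ortho substituent, is borylated, and the C–B bond is then oxidised to C–OH (C–H borylation/oxidation sequence).

**Step 2**
Reactants: 3 5-bromobenzene-1,3-diol
Product: 4 1,3-bis(benzyloxy)-5-bromobenzene
Conditions: BnBr (2.2 equiv), K2CO3, DMF, 60 °C
Reagents that add atoms: benzyl bromide, BrCc1ccccc1
Why: Williamson etherification of both phenoxides gives benzyl ethers that survive every later step and fall in the final hydrogenolysis.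

**Step 3**
Reactants: 4 1,3-bis(benzyloxy)-5-bromobenzene
Product: 6 2,4-bis(benzyloxy)-6-bromobenzaldehyde, via aryl iminium salt 5 (not isolated)
Conditions: POCl3 (2 equiv), DMF, 0 to 80 °C; then H2O, 60 °C
Reagents that add atoms: N,N-dimethylformamide, CN(C)C=O; water, O
Why: Vilsmeier–Haack formylation of the electron-rich arene goes para to one benzyloxy group and ortho to the other, next to bromine, as with the known dimethoxy analogue, and avoids the crowded site between the two ethers.

**Step 4**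
Reactants: 6 2,4-bis(benzyloxy)-6-bromobenzaldehyde
Product: 7 2,4-bis(benzyloxy)-6-bromobenzoic acid
Conditions: NaClO2, NaH2PO4, 2-methylbut-2-ene, t-BuOH/THF/H2O, rt
Reagents that add atoms: sodium chlorite, [Na+].[O-]Cl=O
Why: Pinnick oxidation converts the hindered aryl aldehyde to the acid while 2-methylbut-2-ene traps hypochlorous acid so the electron-rich ring is not chlorinated.

**Step 5**
Reactants: 8 (S)-3-hydroxybutanoic acid
Product: 9 4-methoxybenzyl (S)-3-hydroxybutanoate
Conditions: KHCO3, 4-methoxybenzyl chloride, DMF, rt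
Reagents that add atoms: 4-methoxybenzyl chloride, COc1ccc(CCl)cc1
Why: Carboxylate O-alkylation under bicarbonate conditions leaves the secondary alcohol and its (S) centre untouched and gives an ester that is acid-labile yet also hydrogenolysable.

**Step 6**
Reactants: 7 2,4-bis(benzyloxy)-6-bromobenzoic acid; 9 4-methoxybenzyl (S)-3-hydroxybutanoate
Product: 10 4-methoxybenzyl (R)-3-{[2,4-bis(benzyloxy)-6-bromobenzoyl]oxy}butanoate
Conditions: PPh3, DIAD, toluene, 0 °C to rt
Reagents that add atoms: none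
Why: Mitsunobu esterification suits the doubly ortho-substituted acid because its carboxylate attacks the activated carbinol carbon in an SN2 step, which inverts (S) to the required (R) centre.

**Step 7**
Reactants: 10 4-methoxybenzyl (R)-3-{[2,4-bis(benzyloxy)-6-bromobenzoyl]oxy}butanoate; 11 (R)-2-methyloxirane
Product: 13 4-methoxybenzyl (R)-3-({2,4-bis(benzyloxy)-6-[(R)-2-hydroxypropyl]benzoyl}oxy)butanoate, via (R)-1-iodopropan-2-ol 12 (not isolated)
Conditions: NiCl2(dme) (10 mol %), 2,2'-bipyridine (10 mol %), NaI (0.5 equiv), Et3N·HCl (1.2 equiv), Mn powder (2.5 equiv), 11 (3 equiv), DMPU, 30 °C, sealed tube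
Reagents that add atoms: none
Why: In this nickel-catalysed reductive cross-electrophile coupling, iodide opens the protonated epoxide at CH2 to 12, monovalent nickel abstracts iodine to give the primary 2-hydroxypropyl radical, and this radical is captured by the aryl nickel species formed from 10 and zerovalent nickel and reductively eliminated, so the aryl–CH2 bond forms in a radical step and the epoxide stereocentre is carried over unchanged as (R).

**Step 8**
Reactants: 10 4-methoxybenzyl (R)-3-{[2,4-bis(benzyloxy)-6-bromobenzoyl]oxy}butanoate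
Product: 14 (R)-3-{[2,4-bis(benzyloxy)-6-bromobenzoyl]oxy}butanoic acid
Conditions: TFA/CH2Cl2 (1:5), anisole (5 equiv), 0 °C, 30 min
Reagents that add atoms: none
Why: Acidolysis of the 4-methoxybenzyl ester (the benzylic cation is trapped by anisole in a Friedel–Crafts step) frees the acid, while aryl benzyl ethers, the aryl bromide and the aryl ester are stable to brief cold TFA.

**Step 9**
Reactants: 13 4-methoxybenzyl (R)-3-({2,4-bis(benzyloxy)-6-[(R)-2-hydroxypropyl]benzoyl}oxy)butanoate; 14 (R)-3-{[2,4-bis(benzyloxy)-6-bromobenzoyl]oxy}butanoic acid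
Product: 15 4-methoxybenzyl (R)-3-{[2,4-bis(benzyloxy)-6-((R)-2-{[(R)-3-{[2,4-bis(benzyloxy)-6-bromobenzoyl]oxy}butanoyl]oxy}propyl)benzoyl]oxy}butanoate
Conditions: EDC·HCl (1.5 equiv), DMAP (0.2 equiv), CH2Cl2, 0 °C to rt
Reagents that add atoms: none
Why: Steglich esterification joins the unhindered aliphatic acid to the secondary alcohol with retention at every centre, and low temperature with catalytic DMAP limits E1cB loss of the β-aroyloxy group.

**Step 10**
Reactants: 16 methyl (R)-3-hydroxybutanoate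
Product: 17 (R)-1-chloro-4-hydroxypentan-2-one
Conditions: ClCH2I (2.5 equiv), MeLi·LiBr (3.5 equiv), THF/Et2O, −78 °C; AcOH, −78 °C
Reagents that add atoms: chloroiodomethane, ClCI
Why: Chloromethyllithium, made in the flask by iodine–lithium exchange, adds once to the ester because the chelated tetrahedral dialkoxide survives at −78 °C and collapses to the α-chloro ketone only on acidic quench (ester to chloromethyl ketone homologation), with the carbinol centre not involved.

**Step 11**
Reactants: 15 4-methoxybenzyl (R)-3-{[2,4-bis(benzyloxy)-6-((R)-2-{[(R)-3-{[2,4-bis(benzyloxy)-6-bromobenzoyl]oxy}butanoyl]oxy}propyl)benzoyl]oxy}butanoate; 17 (R)-1-chloro-4-hydroxypentan-2-one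
Product: 19 4-methoxybenzyl (R)-3-{[2,4-bis(benzyloxy)-6-((R)-2-{[(R)-3-({2,4-bis(benzyloxy)-6-[(R)-4-hydroxy-2-oxopentyl]benzoyl}oxy)butanoyl]oxy}propyl)benzoyl]oxy}butanoate, via (R)-4-hydroxy-1-iodopentan-2-one 18 (not isolated)
Conditions: NiBr2(dme) (10 mol %), 2,2'-bipyridine (10 mol %), NaI (0.5 equiv), Mn powder (3 equiv), DMA, 40 °C; 17 (2.5 equiv) added over 6 h
Reagents that add atoms: none
Why: Key step, a nickel-catalysed reductive cross-electrophile coupling of an aryl bromide with an α-halo ketone, in which halogen abstraction from 17 or 18 by low-valent nickel gives the α-keto alkyl radical that combines with the aryl nickel species formed from 15 and zerovalent nickel and reductively eliminates, so the aryl–CH2 bond is forged with the (R) carbinol preformed and unprotected while esters, benzyl ethers and the free hydroxyl are inert to the near-neutral reductive medium.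

**Step 12**
Reactants: 19 4-methoxybenzyl (R)-3-{[2,4-bis(benzyloxy)-6-((R)-2-{[(R)-3-({2,4-bis(benzyloxy)-6-[(R)-4-hydroxy-2-oxopentyl]benzoyl}oxy)butanoyl]oxy}propyl)benzoyl]oxy}butanoate
Product: 20 (R)-3-{[2,4-dihydroxy-6-((R)-2-{[(R)-3-({2,4-dihydroxy-6-[(R)-4-hydroxy-2-oxopentyl]benzoyl}oxy)butanoyl]oxy}propyl)benzoyl]oxy}butanoic acid
Conditions: H2 (1 atm), Pd/C (10 wt % Pd), EtOAc/MeOH, rt
Reagents that add atoms: none
Why: Catalytic hydrogenolysis cleaves the four aryl benzyl ethers and the 4-methoxybenzyl ester in one operation, while the esters, the benzyl ketone and the secondary alcohol are not reduced and no stereocentre is touched.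

**Compound list**
1 | 3-bromophenol | Oc1cccc(Br)c1 | starting material
2 | 2-[3-bromo-5-(4,4,5,5-tetramethyl-1,3,2-dioxaborolan-2-yl)phenoxy]-4,4,5,5-tetramethyl-1,3,2-dioxaborolane | CC1(C)OB(Oc2cc(Br)cc(c2)B2OC(C)(C)C(C)(C)O2)OC1(C)C | intermediate
3 | 5-bromobenzene-1,3-diol | Oc1cc(O)cc(Br)c1 | intermediate
4 | 1,3-bis(benzyloxy)-5-bromobenzene | Brc1cc(OCc2ccccc2)cc(OCc2ccccc2)c1 | intermediate
5 | N-{[2,4-bis(benzyloxy)-6-bromophenyl]methylidene}-N-methylmethanaminium dichlorophosphate | C[N+](C)=Cc1c(Br)cc(OCc2ccccc2)cc1OCc1ccccc1.[O-]P(Cl)(Cl)=O | intermediate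
6 | 2,4-bis(benzyloxy)-6-bromobenzaldehyde | O=Cc1c(Br)cc(OCc2ccccc2)cc1OCc1ccccc1 | intermediate
7 | 2,4-bis(benzyloxy)-6-bromobenzoic acid | OC(=O)c1c(Br)cc(OCc2ccccc2)cc1OCc1ccccc1 | intermediate
8 | (S)-3-hydroxybutanoic acid | C[C@H](O)CC(=O)O | starting material
9 | 4-methoxybenzyl (S)-3-hydroxybutanoate | C[C@H](O)CC(=O)OCc1ccc(OC)cc1 | intermediate
10 | 4-methoxybenzyl (R)-3-{[2,4-bis(benzyloxy)-6-bromobenzoyl]oxy}butanoate | C[C@H](CC(=O)OCc1ccc(OC)cc1)OC(=O)c1c(Br)cc(OCc2ccccc2)cc1OCc1ccccc1 | intermediate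
11 | (R)-2-methyloxirane | C[C@@H]1CO1 | starting material
12 | (R)-1-iodopropan-2-ol | C[C@@H](O)CI | intermediate
13 | 4-methoxybenzyl (R)-3-({2,4-bis(benzyloxy)-6-[(R)-2-hydroxypropyl]benzoyl}oxy)butanoate | C[C@@H](O)Cc1cc(OCc2ccccc2)cc(OCc2ccccc2)c1C(=O)O[C@H](C)CC(=O)OCc1ccc(OC)cc1 | intermediate
14 | (R)-3-{[2,4-bis(benzyloxy)-6-bromobenzoyl]oxy}butanoic acid | C[C@H](CC(=O)O)OC(=O)c1c(Br)cc(OCc2ccccc2)cc1OCc1ccccc1 | intermediate
15 | 4-methoxybenzyl (R)-3-{[2,4-bis(benzyloxy)-6-((R)-2-{[(R)-3-{[2,4-bis(benzyloxy)-6-bromobenzoyl]oxy}butanoyl]oxy}propyl)benzoyl]oxy}butanoate | C[C@H](Cc1cc(OCc2ccccc2)cc(OCc2ccccc2)c1C(=O)O[C@H](C)CC(=O)OCc1ccc(OC)cc1)OC(=O)C[C@@H](C)OC(=O)c1c(Br)cc(OCc2ccccc2)cc1OCc1ccccc1 | intermediate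
16 | methyl (R)-3-hydroxybutanoate | C[C@@H](O)CC(=O)OC | starting material
17 | (R)-1-chloro-4-hydroxypentan-2-one | C[C@@H](O)CC(=O)CCl | intermediate
18 | (R)-4-hydroxy-1-iodopentan-2-one | C[C@@H](O)CC(=O)CI | intermediate
19 | 4-methoxybenzyl (R)-3-{[2,4-bis(benzyloxy)-6-((R)-2-{[(R)-3-({2,4-bis(benzyloxy)-6-[(R)-4-hydroxy-2-oxopentyl]benzoyl}oxy)butanoyl]oxy}propyl)benzoyl]oxy}butanoate | C[C@H](Cc1cc(OCc2ccccc2)cc(OCc2ccccc2)c1C(=O)O[C@H](C)CC(=O)OCc1ccc(OC)cc1)OC(=O)C[C@@H](C)OC(=O)c1c(OCc2ccccc2)cc(OCc2ccccc2)cc1CC(=O)C[C@@H](C)O | intermediate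
20 | (R)-3-{[2,4-dihydroxy-6-((R)-2-{[(R)-3-({2,4-dihydroxy-6-[(R)-4-hydroxy-2-oxopentyl]benzoyl}oxy)butanoyl]oxy}propyl)benzoyl]oxy}butanoic acid | C[C@H](Cc1cc(O)cc(O)c1C(=O)O[C@H](C)CC(=O)O)OC(=O)C[C@@H](C)OC(=O)c1c(O)cc(O)cc1CC(=O)C[C@@H](C)O | target

**Step count:** 12 steps in total. Longest linear sequence: 9 steps (steps 1, 2, 3, 4, 6, 7, 9, 11, 12).

**Steps most likely to fail**

Step 11 is the riskiest. The unprotected chloro ketone can be reduced to the simple ketone, can close onto its own hydroxyl to a furanone, or can homocouple, all on a precious late intermediate. The fallback sets out from 15 and comes back at 20. Commercial (R)-pent-4-yn-2-ol F1 is benzylated (NaH, BnBr, THF) to (R)-4-(benzyloxy)pent-1-yne F2. Sonogashira coupling of 15 with it (PdCl2(PPh3)2, CuI, iPr2NH, THF, 50 °C) gives the alkyne-coupled tetraester F3. Hydration with a monovalent gold catalyst (AuCl(PPh3)/AgOTf, wet dioxane, rt) is steered by 6-endo attack of the neighbouring ester carbonyl, which puts the ketone on the carbon remote from the ring and gives the O-benzyl keto tetraester F4. The hydrogenolysis of step 12, applied to F4, delivers 20.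

Step 7 is next. The ortho-ester aryl bromide is electron-rich and may couple slowly, the volatile epoxide may give some branched isomer, and the new alkoxide could lactonise onto the aryl ester. The fallback sets out from 4 and comes back at 15, replacing the radical coupling by polar chemistry before the carboxyl group exists. Bromine–lithium exchange on 4 (n-BuLi, THF, −78 °C) and BF3·OEt2-promoted opening of 11 at CH2 give (R)-1-[3,5-bis(benzyloxy)phenyl]propan-2-ol F5. Steglich esterification with 14 gives the bromo diester F6. Vilsmeier–Haack formylation ortho to the side chain gives the aldehyde F7, and Pinnick oxidation gives the acid F8. Mitsunobu esterification of F8 with 9 then gives 15.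

Step 10 is third. The free hydroxyl consumes base, and over-addition or cyclisation of the chloro ketone is possible if the quench is not cold and acidic. The fallback sets out from 16 and comes back at 17. Acyl transfer from 16 to dimethylsulfoxonium methylide (Me3S(O)I, KOtBu, THF, reflux) gives dimethylsulfoxonium (R)-4-hydroxy-2-oxopentylide F9. HCl in THF (LiCl, MsOH, 65 °C) converts F9 into 17.

**Further compounds**
F1 | step 11 | (R)-pent-4-yn-2-ol | C[C@@H](O)CC#C
F2 | step 11 | (R)-4-(benzyloxy)pent-1-yne | C[C@@H](OCc1ccccc1)CC#C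
F3 | step 11 | alkyne-coupled tetraester | C[C@H](Cc1cc(OCc2ccccc2)cc(OCc2ccccc2)c1C(=O)O[C@H](C)CC(=O)OCc1ccc(OC)cc1)OC(=O)C[C@@H](C)OC(=O)c1c(OCc2ccccc2)cc(OCc2ccccc2)cc1C#CC[C@@H](C)OCc1ccccc1
F4 | step 11 | O-benzyl keto tetraester | C[C@H](Cc1cc(OCc2ccccc2)cc(OCc2ccccc2)c1C(=O)O[C@H](C)CC(=O)OCc1ccc(OC)cc1)OC(=O)C[C@@H](C)OC(=O)c1c(OCc2ccccc2)cc(OCc2ccccc2)cc1CC(=O)C[C@@H](C)OCc1ccccc1
F5 | step 7 | (R)-1-[3,5-bis(benzyloxy)phenyl]propan-2-ol | C[C@@H](O)Cc1cc(OCc2ccccc2)cc(OCc2ccccc2)c1
F6 | step 7 | bromo diester | C[C@H](Cc1cc(OCc2ccccc2)cc(OCc2ccccc2)c1)OC(=O)C[C@@H](C)OC(=O)c1c(Br)cc(OCc2ccccc2)cc1OCc1ccccc1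
F7 | step 7 | aldehyde | C[C@H](Cc1cc(OCc2ccccc2)cc(OCc2ccccc2)c1C=O)OC(=O)C[C@@H](C)OC(=O)c1c(Br)cc(OCc2ccccc2)cc1OCc1ccccc1
F8 | step 7 | acid | C[C@H](Cc1cc(OCc2ccccc2)cc(OCc2ccccc2)c1C(=O)O)OC(=O)C[C@@H](C)OC(=O)c1c(Br)cc(OCc2ccccc2)cc1OCc1ccccc1
F9 | step 10 | dimethylsulfoxonium (R)-4-hydroxy-2-oxopentylide | C[C@@H](O)CC(=O)C=S(C)(C)=O
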